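**Partner balance.** I take it that each unit of target has used one unit of partner, so the fraction of partner left is one minus the target fraction times the ratio of the two charges. That ratio is 1.05 in Sunday's run and 1.58 in Wednesday's.

| flask | starting material | partner | remark | time |
|---|---|---|---|---|
| Sunday's | 0.80 M | 0.76 M | the very flask that is asked about, followed so far |  |
| Wednesday's | 1.2 M | 0.76 M | run made earlier |  |
| flask | 0.80 M | 0.760 M |  | 2.5 min |

- Sunday's (time / s: target / %, starting material / %): 10.0: 12, 23; 12.0: 12, 21; 25.0: 18, 9; 60.0: 28, 9
- Wednesday's (time / min: target / %, starting material / %): 0.333: 15, 11; 0.833: 20, 7; 1.50: 23, 3; 2.50: 29, 8

(standard deviation of a reading: 2 percentage points)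

- amount of target in percent of the starting material charged, at 15 s, 50 s, 1.5 min and 2.5 min

- the numbers in the tables scatter by 2 percentage points (one standard deviation)

**Late constant.** Sunday's starting material reads a mean of 9.00 % at its last two times while the target still climbs, so I expect the rise to follow the starting material fraction times the partner fraction. Sunday's last two readings give 2.51 /min, and Wednesday's readings give 1.37 /min. Their mean, 1.94 /min, is my late constant, the rise of the target fraction per minute divided by the fractions of starting material and partner. It is a pseudo-first-order constant taken at full partner, and it is a reading with the scatter of its readings.

**The settings.** Raising the starting material charge should cost more partner fraction per point of target, by the two ratios above. Wednesday's target reads 29 % at 2.50 min, and Sunday's reads 28 % at 60.0 s. The partner charge is 0.76 M in both runs, so my constant holds for that charge. Time should slow the rise as the partner fraction falls, so I reckon in rounds.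

**My reckoning.** I start from Sunday's 28 % at 60.0 s and hold the starting material at 9.00 %. My first round, with the partner fraction of that moment, puts the target at 46.5 % at 2.5 min. Putting that answer back, with the partner fraction taken at the middle of the stretch, gives 43.9 %.

**The forecast.** It gives 14 %, 25 %, 33 % and 42 %, holding that “most material is held in an unmeasured intermediate”. My last point stands above its last point by 1.9 percentage points.

**The result.** The flask gives 14.5 %, 22.5 %, 28.0 % and 34.7 %.

    starting material ⇌ side product A (K = 0.705, k = 0.0490 /s)
    starting material ⇌ intermediate A (K = 8.90, k = 0.108 /s)
    starting material + partner → intermediate B (k = 0.0395 /M/s)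
    intermediate B → target (k = 0.442 /s)
    intermediate B → side product B (k = 0.00870 /s)

In the flask at 2.50 min intermediate A holds 55.1 % beside 5.4 % of starting material. The late constant on that 5.4 % and on the 63 % of partner gives a rise of 0.0653 /min at that moment, and the flask's mean rise from 1.5 min to 2.5 min is 0.0670 /min. With twice the starting material in the flask the target comes to 29.1 %, and the partner balance then reckons 38.9 % of that flask's partner charge as left.

The data come from a simulation with constants of no real substance; the scatter is artificial.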